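The quinone (C1=O, C2–OMe, C3–H, C4=O, C5–CH3, C6–henicosyl) is treated as an oxidised, decarboxylated alkylresorcinol, and the plan rests on disconnecting its C1–C6 ring bond. The feature exploited is the 1,3-oxygen pattern at C2 and C4 together with the C5 methyl and the C6 chain on the six-membered carbocycle: this is the imprint of a linear chain with ketones at alternate carbons. One intramolecular aldol of methyl 6-methyl-3,5,7-trioxooctacosanoate (9), a linear triketo ester with the docosanoyl ketone at one end, the ester at the other and a methyl branch beside that ketone, closes the ring and aromatises it to resorcylate 11 with all four substituents in place.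

Key step: step 4

Remark: the target has no stereocentre. Compounds 9 and 10 are drawn as keto tautomers although both should exist as enol mixtures; their sp3 centres are racemic and vanish in step 4. "Chain" locants are those of the octacosanoate 9, and chain C2, C3, C4, C5, C6, C7 become ring C1, C2, C3, C4, C5, C6 of the quinone.

Step 1
Reactants: 1 docosanoic acid
Product: 3 N-methoxy-N-methyldocosanamide, via N-docosanoylimidazole 2 (not isolated)
Conditions: CDI, THF, 45 °C; then MeNHOMe·HCl, rt
Reagents that add atoms: N,O-dimethylhydroxylamine hydrochloride, CNOC.Cl (the N(OMe)Me group of 3); 1,1'-carbonyldiimidazole, O=C(n1ccnc1)n1ccnc1 (the imidazolyl group of 2 only)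
Why: Amide formation through an acyl imidazole: CDI activates the acid as 2 with loss of CO2, and N,O-dimethylhydroxylamine displaces imidazole to give the Weinreb amide, with no stereocentre involved.

Step 2
Reactants: 4 methyl acetoacetate; 5 N-methoxy-N-methylpropanamide
Product: 7 methyl 3,5-dioxoheptanoate, via dilithium dianion of methyl acetoacetate 6 (not isolated)
Conditions: LiN(i-Pr)2 (LDA, 2.2 equiv), THF, −78 to 0 °C; then amide 5, −78 to 0 °C; aq. HCl quench
Reagents that add atoms: lithium diisopropylamide, [Li+].CC(C)[N-]C(C)C (the lithium counter-ions of 6 only)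
Why: Weinreb ketone synthesis with a 1,3-dicarbonyl dianion (a crossed Claisen-type γ-acylation): the terminal CH2 carbanion of 6 is its most nucleophilic site, and the N-methoxy chelate holds the adduct until the acid quench, so neither over-addition nor proton transfer from the acidic product should interfere; no stereocentre is formed.

Step 3
Reactants: 7 methyl 3,5-dioxoheptanoate; 3 N-methoxy-N-methyldocosanamide
Product: 9 methyl 6-methyl-3,5,7-trioxooctacosanoate (racemic at C6, enolised; used crude), via trilithium trianion of the diketo ester 8 (not isolated)
Conditions: LiN(i-Pr)2 (LDA, 3.3 equiv), THF, −78 to 0 °C; then 3 in THF, 0 °C to rt; cold dilute aq. HCl, extraction, no chromatography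
Reagents that add atoms: lithium diisopropylamide, [Li+].CC(C)[N-]C(C)C (the lithium counter-ions of 8 only)
Why: Terminal acylation of a β,δ-diketo ester trianion in a Weinreb ketone synthesis: the carbanion formed last, at the CH2 of the ethyl ketone, is the most basic and nucleophilic site of 8 and should add once to the amide, the chelated adduct releasing the third ketone only on quench; the new C6 centre lies between two ketones, is formed racemic and is lost in step 4.

Step 4
Reactants: 9 methyl 6-methyl-3,5,7-trioxooctacosanoate
Product: 11 methyl 2-henicosyl-4,6-dihydroxy-3-methylbenzoate, via cyclic aldol adduct 10 (not isolated)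
Conditions: K2CO3, MeOH/THF, rt; then HCl in MeOH, rt
Reagents that add atoms: none
Why: Carbonate generates the chain C2 enolate (stabilised by ester and ketone; it equilibrates with the more stable C4 enolate, which could only reach four-membered rings and is unproductive), and this carbon adds to the C7 docosanoyl ketone to give β-hydroxy ketone 10, after which acid expels water and the C3 and C5 ketones enolise, so that the new chain C2–C7 bond (ring C1–C6) ends up in a benzene ring. The closest known reaction type is the biomimetic intramolecular aldol aromatisation of 3,5,7-triketo esters to orsellinate-type resorcylates. The single ring closes in a 6-exo-trig mode at the C7 carbonyl, the enolate being endocyclic when written through the C3 oxygen and exocyclic when written through the ester oxygen, and both modes are allowed. No stereocentre survives, because the racemic C6 centre of 9 and the three centres of 10 are all erased on aromatisation. The step needs carbon cyclisation by aldol addition instead of Claisen closure from chain C6 onto C1 or oxygen cyclisation to a pyranone: the methyl group on C6 makes the Claisen product a 2-acyl-2-methylcyclohexane-1,3,5-trione that cannot aromatise and reverts, mild carbonate at room temperature keeps lactonisation of the methyl ester slow, and aromatisation of 10 is the irreversible sink.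

Step 5
Reactants: 11 methyl 2-henicosyl-4,6-dihydroxy-3-methylbenzoate
Product: 13 5-henicosyl-4-methylbenzene-1,3-diol, via free resorcylic acid 12 (not isolated)
Conditions: KOH, H2O/EtOH, reflux, argon; then aq. HCl to pH 1, 60 °C
Reagents that add atoms: potassium hydroxide, [K+].[OH-] (one oxygen of the carboxyl group of 12 only)
Why: Ester saponification followed by protodecarboxylation of a β-resorcylic acid: acid 12 carries hydroxyl groups ortho and para to the carboxyl-bearing carbon, so ipso protonation and loss of CO2 should be easy on warming in acid, as is usual for orsellinate-type esters; no stereocentre is involved.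

Step 6
Reactants: 13 5-henicosyl-4-methylbenzene-1,3-diol
Product: 14 6-henicosyl-2-hydroxy-5-methyl-1,4-benzoquinone (3-henicosyl-5-hydroxy-2-methylcyclohexa-2,5-diene-1,4-dione)
Conditions: (KSO3)2NO (2.5 equiv), aq. KH2PO4, methyltrioctylammonium chloride (cat.), CH2Cl2, rt
Reagents that add atoms: potassium nitrosodisulfonate (Fremy's salt), [K+].[K+].[O]N(S(=O)(=O)[O-])S(=O)(=O)[O-]
Why: Teuber oxidation: the phenoxyl radical formed by the first nitrosodisulfonate radical is trapped by a second one at ring C1, the only unsubstituted carbon para to a hydroxyl group (para to C4–OH, whereas the carbon para to C2–OH is the methylated C5), and loss of imidodisulfonate should give the 1,4-quinone, which is also the tautomer of the ortho-quinone that attack at C1 ortho to C2–OH would give.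

Step 7
Reactants: 14 6-henicosyl-2-hydroxy-5-methyl-1,4-benzoquinone
Product: 15 6-henicosyl-2-methoxy-5-methyl-1,4-benzoquinone (3-henicosyl-5-methoxy-2-methylcyclohexa-2,5-diene-1,4-dione), the target
Conditions: MeOH/CH2Cl2, H2SO4 (cat.), 40 °C
Reagents that add atoms: methanol, CO
Why: Acid-catalysed etherification of a vinylogous carboxylic acid (Fischer-type): the C2–OH is conjugated to the C4 carbonyl through C3, so methanol should add to protonated 14 at C2 and water should leave, giving the thermodynamically preferred 2-methoxy-1,4-quinone and not an ortho-quinone ether, while the fully substituted C5=C6 bond resists conjugate addition.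

Compound list
1 | docosanoic acid | CCCCCCCCCCCCCCCCCCCCCC(=O)O | starting material
2 | 1-(1H-imidazol-1-yl)docosan-1-one (N-docosanoylimidazole) | CCCCCCCCCCCCCCCCCCCCCC(=O)n1ccnc1 | intermediate
3 | N-methoxy-N-methyldocosanamide | CCCCCCCCCCCCCCCCCCCCCC(=O)N(C)OC | intermediate
4 | methyl acetoacetate | CC(=O)CC(=O)OC | starting material
5 | N-methoxy-N-methylpropanamide | CCC(=O)N(C)OC | starting material
6 | dilithium dianion of methyl acetoacetate (dienolate) | [Li+].[Li+].C=C([O-])C=C([O-])OC | intermediate
7 | methyl 3,5-dioxoheptanoate | CCC(=O)CC(=O)CC(=O)OC | intermediate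
8 | trilithium trianion of methyl 3,5-dioxoheptanoate (trienolate, mixture of double-bond isomers) | [Li+].[Li+].[Li+].CC=C([O-])C=C([O-])C=C([O-])OC | intermediate
9 | methyl 6-methyl-3,5,7-trioxooctacosanoate (racemic at C6, enolised) | CCCCCCCCCCCCCCCCCCCCCC(=O)C(C)C(=O)CC(=O)CC(=O)OC | intermediate
10 | methyl 2-henicosyl-2-hydroxy-3-methyl-4,6-dioxocyclohexane-1-carboxylate (mixture of diastereomers, enolised) | CCCCCCCCCCCCCCCCCCCCCC1(O)C(C)C(=O)CC(=O)C1C(=O)OC | intermediate
11 | methyl 2-henicosyl-4,6-dihydroxy-3-methylbenzoate | CCCCCCCCCCCCCCCCCCCCCc1c(C)c(O)cc(O)c1C(=O)OC | intermediate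
12 | 2-henicosyl-4,6-dihydroxy-3-methylbenzoic acid | CCCCCCCCCCCCCCCCCCCCCc1c(C)c(O)cc(O)c1C(=O)O | intermediate
13 | 5-henicosyl-4-methylbenzene-1,3-diol | CCCCCCCCCCCCCCCCCCCCCc1cc(O)cc(O)c1C | intermediate
14 | 6-henicosyl-2-hydroxy-5-methyl-1,4-benzoquinone | CCCCCCCCCCCCCCCCCCCCCC1=C(C)C(=O)C=C(O)C1=O | intermediate
15 | 6-henicosyl-2-methoxy-5-methyl-1,4-benzoquinone | CCCCCCCCCCCCCCCCCCCCCC1=C(C)C(=O)C=C(OC)C1=O | target

Total step count: 7. Longest linear sequence: 6 steps (steps 1, 3, 4, 5, 6, 7 from docosanoic acid; equally steps 2 to 7 from methyl acetoacetate).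

Steps most likely to fail

Step 4. The enolate may close through oxygen instead of carbon, either by lactonisation onto the ester or by cyclodehydration to a 4-pyranone. Methoxide may also cleave the α-methyl β-diketone by a retro-Claisen reaction, or addition to the hindered, α-branched C7 ketone may simply be too slow. The fallback builds the same benzoate by the dihydroresorcylate route and sets out from 3. Reduction of 3 with LiAlH4 in THF at 0 °C should give docosanal F1, and a Wittig reaction with 3-(triphenyl-λ5-phosphanylidene)butan-2-one in refluxing toluene should give (E)-3-methylpentacos-3-en-2-one F2. Michael addition of dimethyl malonate with NaOMe in refluxing MeOH should give dimethyl 2-(3-methyl-2-oxopentacosan-4-yl)propanedioate F3, which should undergo Dieckmann-type closure in the same flask to methyl 2-henicosyl-3-methyl-4,6-dioxocyclohexane-1-carboxylate F4. Bromination and dehydrobromination with Br2 in DMF (0 to 80 °C) should aromatise F4, and the route is rejoined at 11.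

Step 3. The third deprotonation at a secondary carbon may be incomplete, the trianion may act as a base toward the α-CH2 of the amide, or the hindered carbanion may add too slowly, so that starting materials return. The fallback replaces the strongly basic trianion by a neutral silyl polyenol ether and sets out from 7 and 1. Exhaustive silylation of 7 (Me3SiCl/Et3N, then LiN(i-Pr)2 and Me3SiCl at −78 °C) should give 1-methoxy-1,3,5-tris(trimethylsilyloxy)hepta-1,3,5-triene F5, and SOCl2 should convert 1 into docosanoyl chloride F6. A vinylogous Mukaiyama-type acylation of F5 by F6 at the terminal carbon (CH2Cl2, −78 °C to rt, Me3SiOTf cat.), followed by dilute aqueous acid, should rejoin the route at 9.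

Step 6. Mass transfer between the aqueous radical salt and the waxy resorcinol may be poor, the electron-rich hydroxyquinone may be over-oxidised or couple, or attack may occur at C3 between the two hydroxyl groups. The fallback installs the C1 oxygen by formylation and oxygen insertion and sets out from 13. Double O-methylation (Me2SO4, K2CO3, acetone) should give 1-henicosyl-3,5-dimethoxy-2-methylbenzene F7, and Vilsmeier–Haack formylation (POCl3, DMF) at the carbon para to one methoxy group should give 2-henicosyl-4,6-dimethoxy-3-methylbenzaldehyde F8. Baeyer–Villiger oxidation with mCPBA in CH2Cl2 should give 2-henicosyl-4,6-dimethoxy-3-methylphenyl formate F9, and methanolysis (K2CO3, MeOH) should give 2-henicosyl-4,6-dimethoxy-3-methylphenol F10. Oxidative demethylation of F10 with (NH4)2Ce(NO3)6 in MeCN/H2O at 0 °C should remove the para methoxy group and rejoin the route at 15, bypassing 14 and step 7.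

Further compounds
F1 | step 4 | docosanal | CCCCCCCCCCCCCCCCCCCCCC=O
F2 | step 4 | (E)-3-methylpentacos-3-en-2-one | CCCCCCCCCCCCCCCCCCCCC/C=C(\C)C(C)=O
F3 | step 4 | dimethyl 2-(3-methyl-2-oxopentacosan-4-yl)propanedioate (mixture of diastereomers) | CCCCCCCCCCCCCCCCCCCCCC(C(C)C(C)=O)C(C(=O)OC)C(=O)OC
F4 | step 4 | methyl 2-henicosyl-3-methyl-4,6-dioxocyclohexane-1-carboxylate (mixture of diastereomers, enolised) | CCCCCCCCCCCCCCCCCCCCCC1C(C)C(=O)CC(=O)C1C(=O)OC
F5 | step 3 | 1-methoxy-1,3,5-tris(trimethylsilyloxy)hepta-1,3,5-triene (mixture of double-bond isomers) | CC=C(O[Si](C)(C)C)C=C(O[Si](C)(C)C)C=C(OC)O[Si](C)(C)C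
F6 | step 3 | docosanoyl chloride | CCCCCCCCCCCCCCCCCCCCCC(=O)Cl
F7 | step 6 | 1-henicosyl-3,5-dimethoxy-2-methylbenzene | CCCCCCCCCCCCCCCCCCCCCc1cc(OC)cc(OC)c1C
F8 | step 6 | 2-henicosyl-4,6-dimethoxy-3-methylbenzaldehyde | CCCCCCCCCCCCCCCCCCCCCc1c(C)c(OC)cc(OC)c1C=O
F9 | step 6 | 2-henicosyl-4,6-dimethoxy-3-methylphenyl formate | CCCCCCCCCCCCCCCCCCCCCc1c(C)c(OC)cc(OC)c1OC=O
F10 | step 6 | 2-henicosyl-4,6-dimethoxy-3-methylphenol | CCCCCCCCCCCCCCCCCCCCCc1c(C)c(OC)cc(OC)c1O
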